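**Plan**

- Locants used in the text: oxane O1, C2 (CMe2), C3 (Br), C4, C5 (OH), C6 (Me and the cyclohexyl group); cyclohexane C1' (bonded to C6), C3' (Br), C4' (Me, Cl). Systematic names in the compound list number the oxane from the other end.
- Retrosynthetic cuts, in order: C5–OH back to the C5 ketone; C3–Br back to the C3=C4–C5=O enone; C3'–Br/C4'–Cl back to the C3'=C4' alkene; one C2–CH3 bond back to a C2 ketal; O1–C2 (together with C5=O) back to a 5-methyl-2-furyl carbinol; the C6–furyl bond back to a methyl ketone; the cyclohexene back to isoprene and an acrylimide.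
- Enabling feature: in the oxane the hydroxylated C5 is bonded to C6, the quaternary carbon that carries O1, a methyl group and C1'. This O1–C6–C5(O) unit is what the pair carbinol carbon/furan C2 becomes on oxidative ring expansion, while furan C3, C4 and C5 (with its methyl) become C4, C3 and C2.
- Forward order: the cyclohexene ring is built first (Diels–Alder), the furan is joined to the derived methyl ketone, the oxane ring arises by anodic furan oxidation and hemiketalisation, and the second C2 methyl, the ring halogens, C3–Br and C5–OH follow.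
- Stereochemistry: C1' from an auxiliary-controlled Diels–Alder; C6 from a titanium–BINOLate-catalysed furyl transfer, untouched afterwards; C3'/C4' from a Shi epoxide relayed through bromide opening and bromonium participation; C3 from equilibrating HBr addition; C5 from equatorial hydride delivery.

Key step: step 6

Remark: (S)-BINOL is assigned in step 5 on the premise that the titanium–BINOLate catalyst delivers the furyl group to the Si face of a methyl ketone, as it delivers carbon nucleophiles to the Si face of aldehydes; if the facial sense is the reverse, (R)-BINOL is used and nothing else changes.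

**Route**

Step 1
Reactants: 1 (R)-4-benzyloxazolidin-2-one; 2 acryloyl chloride
Product: 3 (R)-3-acryloyl-4-benzyloxazolidin-2-one
Conditions: MeMgBr, THF, 0 °C; then 2, −78 → 0 °C
Reagents that add atoms: none
Why: N-acylation of the oxazolidinone magnesium amide by an acid chloride; no stereocentre is formed and the bromomagnesium salt limits polymerisation of the acrylimide.

Step 2
Reactants: 3 (R)-3-acryloyl-4-benzyloxazolidin-2-one; 4 isoprene
Product: 5 (R)-4-benzyl-3-[(1S)-4-methylcyclohex-3-ene-1-carbonyl]oxazolidin-2-one
Conditions: Et2AlCl (1.4 equiv), 4 (excess), CH2Cl2, −100 °C; then 1 M HCl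
Reagents that add atoms: none
Why: Lewis acid-promoted asymmetric Diels–Alder reaction in which Et2AlCl chelates both imide carbonyls and fixes the s-cis acrylimide, so that the C4 benzyl group shields one face and isoprene adds to the open face with para regiochemistry, setting C1' as S.

Step 3
Reactants: 5 (R)-4-benzyl-3-[(1S)-4-methylcyclohex-3-ene-1-carbonyl]oxazolidin-2-one
Product: 7 (1S)-4-methylcyclohex-3-ene-1-carboxylic acid, via peroxy acid 6 (not isolated)
Conditions: LiOH, H2O2, THF–H2O, 0 °C; then aq. Na2SO3; then HCl to pH 2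
Reagents that add atoms: hydrogen peroxide, OO
Why: Hydroperoxide-mediated cleavage of an N-acyl oxazolidinone, in which the hydroperoxide anion attacks the exocyclic carbonyl, sulfite reduces the peroxy acid before acidification, and the α-stereocentre C1' is not touched.

Step 4
Reactants: 7 (1S)-4-methylcyclohex-3-ene-1-carboxylic acid
Product: 8 1-[(1S)-4-methylcyclohex-3-en-1-yl]ethan-1-one
Conditions: MeLi (2.2 equiv), Et2O, 0 °C; then H2O
Reagents that add atoms: methyllithium, [Li]C
Why: Ketone synthesis from a carboxylic acid and an organolithium, where the second equivalent adds to the lithium carboxylate to give a dilithium gem-diolate that collapses only on hydrolysis, so the reaction should stop at the ketone without epimerising C1'.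

Step 5
Reactants: 8 1-[(1S)-4-methylcyclohex-3-en-1-yl]ethan-1-one; 9 2-methylfuran
Product: 12 (1R)-1-(5-methylfuran-2-yl)-1-[(1S)-4-methylcyclohex-3-en-1-yl]ethan-1-ol, via 5-methyl-2-furyllithium 10 (not isolated), via furylaluminium reagent 11 (not isolated)
Conditions: 9, n-BuLi, THF, 0 °C; Et2AlCl, 0 → 23 °C; then 8, Ti(OiPr)4, (S)-1,1'-bi-2-naphthol (10 mol %), PhMe, 0 °C; neutral aqueous work-up
Reagents that add atoms: none
Why: Catalytic asymmetric 1,2-addition of a heteroaryl–aluminium reagent to a methyl ketone under a titanium–BINOLate catalyst, which distinguishes methyl from the branched cyclohexenyl group and should deliver the furyl group to the Si face, setting C6 as R where the neighbouring C1' (two CH2 arms) offers no useful bias.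

Step 6
Reactants: 12 (1R)-1-(5-methylfuran-2-yl)-1-[(1S)-4-methylcyclohex-3-en-1-yl]ethan-1-ol
Product: 15 (2R)-6-hydroxy-2,6-dimethyl-2-[(1S)-4-methylcyclohex-3-en-1-yl]-2H-pyran-3(6H)-one (hemiketal carbon as anomeric mixture), via dimethoxydihydrofuran 13 (not isolated), via Z-enedione 14 (not isolated)
Conditions: graphite anode, Pt cathode, undivided cell, Et4NOTs, 2,6-lutidine, MeOH, −20 °C, constant current, 2.1 F/mol; then 0.5 M aq. H2SO4, THF, 0 °C
Reagents that add atoms: water, O
Why: Anodic oxidation turns the 2,5-dialkylfuran into its radical cation, which takes up methanol, loses a second electron and a proton and takes up a second methanol to give the 2,5-dimethoxy-2,5-dihydrofuran 13; dilute acid then unmasks both ketals to the Z-enedione 14, whose tertiary hydroxyl adds to the methyl ketone. The closest known reaction type is the electrochemical Achmatowicz rearrangement, a Clauson-Kaas methoxylation of a furfuryl alcohol followed by acid hydrolysis. The six-membered pyranone ring closes by 6-exo-trig hemiketalisation that forms O1–C2, the Z geometry inherited from the furan holding the two ends within reach, and C5 emerges as the ketone. The only new stereocentre, the hemiketal carbon C2, forms as an equilibrating anomeric mixture and is erased in step 8, while C6 and C1' keep their configuration because none of their bonds is broken. The step needs chemoselectivity for the furan over the C3'=C4' alkene, which the much lower oxidation potential of the electron-rich dialkylfuran and the halide-free electrolyte (no anodically formed bromine) should secure. The lutidine buffer keeps the acid-labile tertiary furyl carbinol from ionising before the furan is dearomatised.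

Step 7
Reactants: 15 (2R)-6-hydroxy-2,6-dimethyl-2-[(1S)-4-methylcyclohex-3-en-1-yl]-2H-pyran-3(6H)-one
Product: 16 (2R)-6-methoxy-2,6-dimethyl-2-[(1S)-4-methylcyclohex-3-en-1-yl]-2H-pyran-3(6H)-one (anomeric mixture)
Conditions: MeOH, pyridinium p-toluenesulfonate (cat.), 3 Å molecular sieves, 23 °C
Reagents that add atoms: methanol, CO
Why: Acid-catalysed acetalisation (Fischer-type glycosidation) through the ring oxocarbenium ion; the anomer ratio is irrelevant because C2 is planarised again in step 8.

Step 8
Reactants: 16 (2R)-6-methoxy-2,6-dimethyl-2-[(1S)-4-methylcyclohex-3-en-1-yl]-2H-pyran-3(6H)-one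
Product: 17 (2R)-2,6,6-trimethyl-2-[(1S)-4-methylcyclohex-3-en-1-yl]-2H-pyran-3(6H)-one
Conditions: Me3Al (4 equiv), Me3SiOTf (10 mol %), CH2Cl2, −78 → −20 °C; then aq. NaHCO3
Reagents that add atoms: trimethylaluminium, C[Al](C)C
Why: Lewis acid-mediated ketal substitution (C-glycosylation type) in which the anomeric methoxy group is ionised to the cyclic oxocarbenium ion and a methyl group is transferred from aluminium to C2, which becomes a non-stereogenic gem-dimethyl carbon, while the C5 ketone flanked by quaternary C6 should resist 1,2-addition at low temperature.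

Step 9
Reactants: 17 (2R)-2,6,6-trimethyl-2-[(1S)-4-methylcyclohex-3-en-1-yl]-2H-pyran-3(6H)-one
Product: 18 (2R)-2,6,6-trimethyl-2-[(1R,3S,6S)-6-methyl-7-oxabicyclo[4.1.0]heptan-3-yl]-2H-pyran-3(6H)-one
Conditions: 1,2:4,5-di-O-isopropylidene-β-D-erythro-hexo-2,3-diulo-2,6-pyranose (Shi ketone, 30 mol %), KHSO5, K2CO3, Bu4NHSO4, MeCN–CH2(OMe)2/aq. Na2B4O7 buffer (pH 10.5), 0 °C
Reagents that add atoms: potassium peroxymonosulfate, [K+].[O-]S(=O)(=O)OO
Why: Shi asymmetric epoxidation (dioxirane oxygen transfer through a spiro transition state) of the electron-rich trisubstituted C3'=C4' alkene, the enone being inert; the D-fructose-derived ketone, which gives the R-configured CH carbon in epoxides of 1-substituted cyclohexenes, should deliver oxygen to the face anti to the C1' substituent (3'R, 4'S) by reagent control.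

Step 10
Reactants: 18 (2R)-2,6,6-trimethyl-2-[(1R,3S,6S)-6-methyl-7-oxabicyclo[4.1.0]heptan-3-yl]-2H-pyran-3(6H)-one
Product: 19 (2R)-2-[(1S,3R,4R)-4-bromo-3-hydroxy-4-methylcyclohexyl]-2,6,6-trimethyl-2H-pyran-3(6H)-one
Conditions: 48 % aq. HBr (1.2 equiv), CHCl3, −10 °C; crude product used directly
Reagents that add atoms: hydrogen bromide, Br
Why: Acid-mediated epoxide opening by bromide, in which attack at the tertiary C4' with inversion is both the Markovnikov and the trans-diaxial (Fürst–Plattner) mode for this epoxide diastereomer, so the axial tertiary bromide with an antiperiplanar axial C3' hydroxyl should result, one equivalent of acid at low temperature sparing the hindered enone.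

Step 11
Reactants: 19 (2R)-2-[(1S,3R,4R)-4-bromo-3-hydroxy-4-methylcyclohexyl]-2,6,6-trimethyl-2H-pyran-3(6H)-one
Product: 22 (2R)-2-[(1S,3S,4S)-3-bromo-4-chloro-4-methylcyclohexyl]-2,6,6-trimethyl-2H-pyran-3(6H)-one, via chlorosulfite 20 (not isolated), via diaxial bromochloride 21 (not isolated)
Conditions: SOCl2, CH2Cl2, 0 → 23 °C; concentrate; then PhCl, 100 °C
Reagents that add atoms: thionyl chloride, O=S(Cl)Cl
Why: Chlorodehydroxylation with neighbouring-group participation followed by diaxial-to-diequatorial dihalide rearrangement: the axial C4' bromine displaces the antiperiplanar chlorosulfite to give a bromonium ion on the ring face syn to C1', chloride opens it anti either at C4' (giving 22 at once) or at C3' (giving 21), and heating lets 21 interchange its two halogens, each staying on its own face, so both channels should end in the trans-diequatorial 3'S bromide/4'S chloride.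

Step 12
Reactants: 22 (2R)-2-[(1S,3S,4S)-3-bromo-4-chloro-4-methylcyclohexyl]-2,6,6-trimethyl-2H-pyran-3(6H)-one
Product: 23 (2R,5R)-5-bromo-2-[(1S,3S,4S)-3-bromo-4-chloro-4-methylcyclohexyl]-2,6,6-trimethyloxan-3-one
Conditions: HBr (33 % in AcOH), CH2Cl2, 0 → 23 °C, equilibrating
Reagents that add atoms: hydrogen bromide, Br
Why: Acid-mediated conjugate hydrobromination of the enone under reversible conditions, so that the C3 epimers interconvert by loss and re-addition of HBr and the equatorial 3R bromide (C–Br anti to the C2–O1 bond, free of the gauche C–Br/C–O repulsion of the axial epimer) is expected to be favoured, though perhaps only modestly, any 3S epimer being separated and resubjected.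

Step 13
Reactants: 23 (2R,5R)-5-bromo-2-[(1S,3S,4S)-3-bromo-4-chloro-4-methylcyclohexyl]-2,6,6-trimethyloxan-3-one
Product: 24 caespitol, (2R,3R,5R)-5-bromo-2-[(1S,3S,4S)-3-bromo-4-chloro-4-methylcyclohexyl]-2,6,6-trimethyloxan-3-ol
Conditions: LiBH(s-Bu)3, THF, −78 °C; then H2O
Reagents that add atoms: none
Why: Ketone reduction by a bulky trialkylborohydride, which should approach C5 along the equatorial trajectory, anti to the C6–O1 bond (polar Felkin–Anh model) and clear of the axial C3–H, giving the axial 5R alcohol trans to the equatorial bromine without touching the halides at −78 °C.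

**Compound list**

1 | (R)-4-benzyloxazolidin-2-one | O=C1N[C@H](Cc2ccccc2)CO1 | starting material
2 | acryloyl chloride | C=CC(=O)Cl | starting material
3 | (R)-3-acryloyl-4-benzyloxazolidin-2-one | C=CC(=O)N1[C@H](Cc2ccccc2)COC1=O | intermediate
4 | isoprene | CC(=C)C=C | starting material
5 | (R)-4-benzyl-3-[(1S)-4-methylcyclohex-3-ene-1-carbonyl]oxazolidin-2-one | O=C([C@H]1CCC(C)=CC1)N2[C@H](Cc3ccccc3)COC2=O | intermediate
6 | (1S)-4-methylcyclohex-3-ene-1-carboperoxoic acid | OOC(=O)[C@H]1CCC(C)=CC1 | intermediate
7 | (1S)-4-methylcyclohex-3-ene-1-carboxylic acid | OC(=O)[C@H]1CCC(C)=CC1 | intermediate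
8 | 1-[(1S)-4-methylcyclohex-3-en-1-yl]ethan-1-one | CC(=O)[C@H]1CCC(C)=CC1 | intermediate
9 | 2-methylfuran | Cc1ccco1 | starting material
10 | 5-methyl-2-furyllithium | [Li]c1ccc(C)o1 | intermediate
11 | diethyl(5-methylfuran-2-yl)aluminium (THF adduct) | CC[Al](CC)c1ccc(C)o1 | intermediate
12 | (1R)-1-(5-methylfuran-2-yl)-1-[(1S)-4-methylcyclohex-3-en-1-yl]ethan-1-ol | Cc1ccc(o1)[C@](C)(O)[C@H]1CCC(C)=CC1 | intermediate
13 | (1R)-1-(2,5-dimethoxy-5-methyl-2,5-dihydrofuran-2-yl)-1-[(1S)-4-methylcyclohex-3-en-1-yl]ethan-1-ol (mixture at the two ketal carbons) | COC1(C)C=CC(OC)(O1)[C@](C)(O)[C@H]2CCC(C)=CC2 | intermediate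
14 | (3Z,6R)-6-hydroxy-6-[(1S)-4-methylcyclohex-3-en-1-yl]hept-3-ene-2,5-dione | CC(=O)/C=C\C(=O)[C@](C)(O)[C@H]1CCC(C)=CC1 | intermediate
15 | (2R)-6-hydroxy-2,6-dimethyl-2-[(1S)-4-methylcyclohex-3-en-1-yl]-2H-pyran-3(6H)-one (anomeric mixture) | CC1(O)C=CC(=O)[C@@](C)([C@H]2CCC(C)=CC2)O1 | intermediate
16 | (2R)-6-methoxy-2,6-dimethyl-2-[(1S)-4-methylcyclohex-3-en-1-yl]-2H-pyran-3(6H)-one (anomeric mixture) | COC1(C)C=CC(=O)[C@@](C)([C@H]2CCC(C)=CC2)O1 | intermediate
17 | (2R)-2,6,6-trimethyl-2-[(1S)-4-methylcyclohex-3-en-1-yl]-2H-pyran-3(6H)-one | CC1(C)C=CC(=O)[C@@](C)([C@H]2CCC(C)=CC2)O1 | intermediate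
18 | (2R)-2,6,6-trimethyl-2-[(1R,3S,6S)-6-methyl-7-oxabicyclo[4.1.0]heptan-3-yl]-2H-pyran-3(6H)-one | CC1(C)C=CC(=O)[C@@](C)([C@H]2CC[C@]3(C)O[C@@H]3C2)O1 | intermediate
19 | (2R)-2-[(1S,3R,4R)-4-bromo-3-hydroxy-4-methylcyclohexyl]-2,6,6-trimethyl-2H-pyran-3(6H)-one | CC1(C)C=CC(=O)[C@@](C)([C@H]2CC[C@@](C)(Br)[C@H](O)C2)O1 | intermediate
20 | chlorosulfite ester of 19 at the C3' oxygen | CC1(C)C=CC(=O)[C@@](C)([C@H]2CC[C@@](C)(Br)[C@H](OS(Cl)=O)C2)O1 | intermediate
21 | (2R)-2-[(1S,3R,4R)-4-bromo-3-chloro-4-methylcyclohexyl]-2,6,6-trimethyl-2H-pyran-3(6H)-one (trans-diaxial halogens) | CC1(C)C=CC(=O)[C@@](C)([C@H]2CC[C@@](C)(Br)[C@H](Cl)C2)O1 | intermediate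
22 | (2R)-2-[(1S,3S,4S)-3-bromo-4-chloro-4-methylcyclohexyl]-2,6,6-trimethyl-2H-pyran-3(6H)-one (trans-diequatorial halogens) | CC1(C)C=CC(=O)[C@@](C)([C@H]2CC[C@](C)(Cl)[C@@H](Br)C2)O1 | intermediate
23 | (2R,5R)-5-bromo-2-[(1S,3S,4S)-3-bromo-4-chloro-4-methylcyclohexyl]-2,6,6-trimethyloxan-3-one | CC1(C)O[C@](C)([C@H]2CC[C@](C)(Cl)[C@@H](Br)C2)C(=O)C[C@H]1Br | intermediate
24 | caespitol, (2R,3R,5R)-5-bromo-2-[(1S,3S,4S)-3-bromo-4-chloro-4-methylcyclohexyl]-2,6,6-trimethyloxan-3-ol | CC1(C)O[C@](C)([C@H]2CC[C@](C)(Cl)[C@@H](Br)C2)[C@H](O)C[C@H]1Br | target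

**Count and risks**

Total step count: 13. Longest linear sequence: 13 steps (1 → 24; 2-methylfuran 9 enters at step 5).

Steps most likely to fail:

1. Step 12. The process at risk is stereocontrol at C3: bromide adds fastest along the axial trajectory on the ring face syn to the cyclohexyl group, the equilibrium between the C3 epimers may lie only weakly on the side of the equatorial bromide, and the adduct can shed HBr again on handling. The fallback sets out from 22 and replaces steps 12 and 13. Conjugate borylation with bis(pinacolato)diboron (CuCl, bis[2-(diphenylphosphino)phenyl] ether, NaOt-Bu cat., MeOH, THF, 23 °C) should add boron along the same axial trajectory and give the β-boryl ketone F1. LiBH(s-Bu)3 (THF, −78 °C) is then forced to the face opposite the axial boronate and should give the syn hydroxy boronate F2, with the C5 hydroxyl axial. Base-induced bromodeboronation (NaOMe, Br2, MeOH–THF, 0 °C) replaces boron by bromine with inversion at C3, which turns the easily formed axial C–B bond into the equatorial C–Br bond, and the sequence comes back to the route at 24.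

2. Step 5. The process at risk is facial discrimination in the furyl transfer: the catalyst class is established for aryl methyl ketones, and an enolisable, α-branched dialkyl ketone may react sluggishly or with low selectivity at C6. The fallback sets out from 8 and 9: 5-methyl-2-furyllithium 10 (n-BuLi, THF, 0 °C) is added to 8 without catalyst at −78 °C, which should give 12 together with its C6 epimer, the (1S)-carbinol F3. Because C1' is already fixed, the two are diastereomers and are separated by chromatography, and the route is rejoined at 12.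

3. Step 9. The process at risk is facial selectivity in the epoxidation of a remote, weakly biased ring alkene, where reagent control has to do all the work, together with decomposition of the ketone catalyst. The fallback sets out from 17 and uses substrate control instead. N-Bromosuccinimide in THF–H2O (0 °C) should give the trans-diaxial bromohydrin F4 through reversible bromonium formation and axial attack of water at the tertiary carbon. K2CO3 in MeOH closes it to the diastereomeric epoxide F5, with oxygen syn to the C1' substituent. LiCl with AcOH in THF opens this epoxide at the secondary C3' in the trans-diaxial sense to give the chlorohydrin F6. HBr (CH2Cl2, −20 °C) then exchanges the axial tertiary hydroxyl for bromine with retention, through capture of the β-chloro cation anti to chlorine. This gives 21, where the fallback comes back to the route; 21 is heated to 22 as in the second stage of step 11.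

Further compounds
F1 | step 12 | (2R,5S)-2-[(1S,3S,4S)-3-bromo-4-chloro-4-methylcyclohexyl]-2,6,6-trimethyl-5-(4,4,5,5-tetramethyl-1,3,2-dioxaborolan-2-yl)oxan-3-one | CC1(C)O[C@](C)([C@H]2CC[C@](C)(Cl)[C@@H](Br)C2)C(=O)C[C@@H]1B3OC(C)(C)C(C)(C)O3
F2 | step 12 | (2R,3R,5S)-2-[(1S,3S,4S)-3-bromo-4-chloro-4-methylcyclohexyl]-2,6,6-trimethyl-5-(4,4,5,5-tetramethyl-1,3,2-dioxaborolan-2-yl)oxan-3-ol | CC1(C)O[C@](C)([C@H]2CC[C@](C)(Cl)[C@@H](Br)C2)[C@H](O)C[C@@H]1B3OC(C)(C)C(C)(C)O3
F3 | step 5 | (1S)-1-(5-methylfuran-2-yl)-1-[(1S)-4-methylcyclohex-3-en-1-yl]ethan-1-ol | Cc1ccc(o1)[C@@](C)(O)[C@H]1CCC(C)=CC1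
F4 | step 9 | (2R)-2-[(1S,3R,4R)-3-bromo-4-hydroxy-4-methylcyclohexyl]-2,6,6-trimethyl-2H-pyran-3(6H)-one | CC1(C)C=CC(=O)[C@@](C)([C@H]2CC[C@@](C)(O)[C@H](Br)C2)O1
F5 | step 9 | (2R)-2,6,6-trimethyl-2-[(1S,3S,6R)-6-methyl-7-oxabicyclo[4.1.0]heptan-3-yl]-2H-pyran-3(6H)-one | CC1(C)C=CC(=O)[C@@](C)([C@H]2CC[C@@]3(C)O[C@H]3C2)O1
F6 | step 9 | (2R)-2-[(1S,3R,4R)-3-chloro-4-hydroxy-4-methylcyclohexyl]-2,6,6-trimethyl-2H-pyran-3(6H)-one | CC1(C)C=CC(=O)[C@@](C)([C@H]2CC[C@@](C)(O)[C@H](Cl)C2)O1
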